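## Retrosynthetic overview

1. Ferutinin ⇐ jaeschkeanadiol by selective acylation of the secondary OH with a protected 4-hydroxybenzoyl unit.
2. Jaeschkeanadiol ⇐ trans-fused C3 ketone: i-Pr adds anti to the angular methyl (sets C3); the C3-OH then directs hydride to C4; the C6 methyl comes from an ester.
3. trans ring fusion ⇐ stereospecific semipinacol 1,2-hydride shift of a syn-epoxy alcohol (CBS reduction, then directed epoxidation).
4. Hydroazulene core and C8a quaternary centre ⇐ key step: Rh(II)-catalysed asymmetric vinylcarbenoid [4+3] (cyclopropanation / divinylcyclopropane Cope) of methyl vinyldiazoacetate with 3-methyl-2-vinylcyclopentenone.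
5. Ring order: the five-membered ring is bought; the seven-membered ring is annulated onto it in the key step.

Convention: azulene numbering (C3 = carbinol bearing i-Pr, C3a/C8a = ring fusion, C4 = acyloxy carbon, C6 = vinylic methyl carbon); β = face of the C8a methyl.

Assumption: Rh2(S-DOSP)4 gives the (8aR) series, assigned by analogy with the styrene model (S-catalyst → (1S,2S) E-cyclopropane); if the sense is reversed on this diene, use Rh2(R-DOSP)4.

## Route

**Step 1**
Reactants: 1, 2-bromo-3-methylcyclopent-2-en-1-one; 2, potassium vinyltrifluoroborate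
Product: 3, 3-methyl-2-vinylcyclopent-2-en-1-one
Conditions: PdCl2(dppf) (3 mol%), Et3N, n-PrOH, 90 °C; use promptly
Reagents that add atoms: potassium vinyltrifluoroborate (2), C=C[B-](F)(F)F.[K+]
Why: Suzuki–Miyaura coupling of an α-bromoenone with a vinyltrifluoroborate; no stereocentre formed.

**Step 2**
Reactants: 4, methyl but-3-enoate; 5, 4-acetamidobenzenesulfonyl azide (p-ABSA)
Product: 6, methyl 2-diazobut-3-enoate (used at once as a cold solution)
Conditions: p-ABSA, DBU, MeCN, 0 °C
Reagents that add atoms: p-ABSA (5), CC(=O)Nc1ccc(cc1)S(=O)(=O)N=[N+]=[N-] (transfers N2)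
Why: Regitz diazo transfer to the α-CH2 activated by both ester and vinyl; the product is kept cold because it slowly electrocyclises to a pyrazole.

**Step 3 (key step)**
Reactants: 3, 3-methyl-2-vinylcyclopent-2-en-1-one; 6, methyl 2-diazobut-3-enoate
Product: 7, methyl (8aR)-8a-methyl-3-oxo-1,2,3,5,8,8a-hexahydroazulene-6-carboxylate
Conditions: Rh2(S-DOSP)4 (1 mol%), hexanes/PhMe, −40 °C → rt (slow addition of 6); then PhMe, 110 °C
Reagents that add atoms: methyl 2-diazobut-3-enoate (6), COC(=O)C(=[N+]=[N-])C=C (N2 lost)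
Why: Tandem asymmetric cyclopropanation / cis-divinylcyclopropane Cope rearrangement (formal [4+3]): the donor/acceptor carbenoid cyclopropanates only the terminal vinyl group E-selectively, the catalyst fixes the cyclopropane configuration, and the boat Cope transfers it to the C8a quaternary centre while closing the seven-membered ring; heating is needed because the ring methyl is the "inside" substituent in the boat.

**Step 4**
Reactants: 7
Product: 8, methyl (3S,8aR)-3-hydroxy-8a-methyl-1,2,3,5,8,8a-hexahydroazulene-6-carboxylate (3-OH β, cis to the C8a methyl)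
Conditions: (R)-Me-CBS (20 mol%), catecholborane, PhMe, −78 °C
Reagents that add atoms: none (hydride only)
Why: Corey–Bakshi–Shibata reduction with the alkylidene carbon C3a as the large group; reagent control delivers hydride to the α-face to give the 3β-alcohol, overriding the weak substrate bias; the enoate is untouched.

**Step 5**
Reactants: 8; 9, tert-butyl hydroperoxide
Product: 10, methyl (3S,3aR,4R,8aR)-3a,4-epoxy-3-hydroxy-8a-methyl-1,2,3,3a,4,5,8,8a-octahydroazulene-6-carboxylate (epoxide O and 3-OH both β)
Conditions: VO(acac)2 (5 mol%), t-BuOOH, CH2Cl2, 0 °C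
Reagents that add atoms: tert-butyl hydroperoxide (9), CC(C)(C)OO (adds O)
Why: Vanadium-catalysed hydroxyl-directed epoxidation delivers oxygen syn to the 3β-OH; the electron-poor enoate alkene does not react.

**Step 6**
Reactants: 10; 11, trimethylsilyl triflate
Product: 12, methyl (3aS,4R,8aR)-8a-methyl-3-oxo-4-[(trimethylsilyl)oxy]-1,2,3,3a,4,5,8,8a-octahydroazulene-6-carboxylate (H-3a α, trans-fused; 4-OTMS β), used crude
Conditions: TMSOTf (2.2 equiv), i-Pr2NEt, CH2Cl2, −78 → −45 °C; NaHCO3 quench
Reagents that add atoms: TMSOTf (11), C[Si](C)(C)OS(=O)(=O)C(F)(F)F (adds Me3Si)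
Why: Type-III semipinacol ("non-aldol aldol") rearrangement: the epoxide ionises at tertiary C3a with concerted 1,2-shift of the antiperiplanar α C3–H onto the α-face of C3a, pushed by the silyloxy group; this sets the trans ring fusion stereospecifically and unveils the C3 ketone.

**Step 7**
Reactants: 12; 13, isopropylmagnesium chloride
Product: 14, methyl (3R,3aS,4R,8aR)-3,4-dihydroxy-8a-methyl-3-(propan-2-yl)-1,2,3,3a,4,5,8,8a-octahydroazulene-6-carboxylate (3-OH β, i-Pr α, 4-OH β)
Conditions: i-PrMgCl, CeCl3, THF, −78 °C; then citric acid, MeOH (removes TMS)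
Reagents that add atoms: isopropylmagnesium chloride (13), CC(C)[Mg]Cl
Why: Organocerium 1,2-addition to the trans-fused cyclopentanone from the α-face, anti to the angular methyl and the 4β-OTMS, gives 3β-OH/3α-i-Pr (3R); low basicity limits enolisation and the enoate is inert at −78 °C.

**Step 8**
Reactants: 14
Product: 15, (3R,3aS,4R,8aR)-6-(hydroxymethyl)-8a-methyl-3-(propan-2-yl)-1,2,3,3a,4,5,8,8a-octahydroazulene-3,4-diol
Conditions: DIBAL-H (5 equiv), CH2Cl2, −78 → 0 °C
Reagents that add atoms: none (hydride only)
Why: DIBAL 1,2-reduction of the enoate to the primary allylic alcohol; no stereocentre affected.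

**Step 9**
Reactants: 15
Product: 16, (3R,3aS,4R,8aR)-6,8a-dimethyl-3-(propan-2-yl)-1,2,3,3a,4,5,8,8a-octahydroazulene-3,4-diol (4-epi-jaeschkeanadiol)
Conditions: SO3·pyridine (1.2 equiv), THF, 0 °C; then LiAlH4, 0 °C → rt
Reagents that add atoms: none (sulfate is a transient leaving group; hydride only)
Why: Corey-type allylic deoxygenation: the unhindered primary allylic OH is sulfated selectively and displaced by hydride (SN2, no alkene transposition) to give the C6 methyl; the hindered 4β-OH and tertiary OH are left.

**Step 10**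
Reactants: 16
Product: 17, (3R,3aR,8aR)-3-hydroxy-6,8a-dimethyl-3-(propan-2-yl)-2,3,3a,5,8,8a-hexahydroazulen-4(1H)-one (same geometry at C3a; descriptor changes by CIP priority)
Conditions: Dess–Martin periodinane, NaHCO3, CH2Cl2, 0 °C → rt
Reagents that add atoms: none
Why: Dess–Martin oxidation of the only secondary alcohol under neutral conditions, so the β-hydroxy ketone does not retro-aldolise, C3a does not epimerise and the β,γ-alkene does not move.

**Step 11**
Reactants: 17
Product: 18, jaeschkeanadiol, (3R,3aS,4S,8aR)-6,8a-dimethyl-3-(propan-2-yl)-1,2,3,3a,4,5,8,8a-octahydroazulene-3,4-diol (4-OH α)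
Conditions: Me4NBH(OAc)3, AcOH/MeCN, −20 °C
Reagents that add atoms: none (hydride only)
Why: Evans–Saksena hydroxyl-directed reduction: the 3β-alkoxyborohydride delivers hydride intramolecularly to the β-face of the C4 ketone, giving the 1,3-anti diol (4α-OH, 4S).

**Step 12**
Reactants: 18; 19, 4-acetoxybenzoyl chloride
Product: 20, (3R,3aS,4S,8aR)-3-hydroxy-6,8a-dimethyl-3-(propan-2-yl)-1,2,3,3a,4,5,8,8a-octahydroazulen-4-yl 4-(acetyloxy)benzoate
Conditions: DMAP, pyridine, CH2Cl2, 0 °C → rt
Reagents that add atoms: 4-acetoxybenzoyl chloride (19), CC(=O)Oc1ccc(cc1)C(Cl)=O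
Why: DMAP-catalysed acylation occurs only at the secondary 4-OH; the tertiary 3-OH is inert; configuration retained.

**Step 13**
Reactants: 20
Product: 21, ferutinin
Conditions: pyrrolidine, CH2Cl2, 0 °C → rt
Reagents that add atoms: none
Why: Chemoselective aminolysis of the activated phenolic acetate; the hindered secondary benzoate is untouched.

## Compound list

1 | 2-bromo-3-methylcyclopent-2-en-1-one | CC1=C(Br)C(=O)CC1 | starting material
2 | potassium vinyltrifluoroborate | C=C[B-](F)(F)F.[K+] | starting material
3 | 3-methyl-2-vinylcyclopent-2-en-1-one | CC1=C(C=C)C(=O)CC1 | intermediate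
4 | methyl but-3-enoate | COC(=O)CC=C | starting material
5 | 4-acetamidobenzenesulfonyl azide | CC(=O)Nc1ccc(cc1)S(=O)(=O)N=[N+]=[N-] | starting material (reagent)
6 | methyl 2-diazobut-3-enoate | COC(=O)C(=[N+]=[N-])C=C | intermediate
7 | methyl (8aR)-8a-methyl-3-oxo-1,2,3,5,8,8a-hexahydroazulene-6-carboxylate | COC(=O)C1=CC[C@@]2(C)CCC(=O)C2=CC1 | intermediate
8 | methyl (3S,8aR)-3-hydroxy-8a-methyl-1,2,3,5,8,8a-hexahydroazulene-6-carboxylate | COC(=O)C1=CC[C@@]2(C)CC[C@H](O)C2=CC1 | intermediate
9 | tert-butyl hydroperoxide | CC(C)(C)OO | starting material (reagent)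
10 | methyl (3S,3aR,4R,8aR)-3a,4-epoxy-3-hydroxy-8a-methyl-octahydroazulene-6-carboxylate | COC(=O)C1=CC[C@@]2(C)CC[C@H](O)[C@]23O[C@@H]3C1 | intermediate
11 | trimethylsilyl trifluoromethanesulfonate | C[Si](C)(C)OS(=O)(=O)C(F)(F)F | starting material (reagent)
12 | methyl (3aS,4R,8aR)-8a-methyl-3-oxo-4-(trimethylsilyloxy)-octahydroazulene-6-carboxylate | COC(=O)C1=CC[C@@]2(C)CCC(=O)[C@@H]2[C@H](O[Si](C)(C)C)C1 | intermediate
13 | isopropylmagnesium chloride | CC(C)[Mg]Cl | starting material (reagent)
14 | methyl (3R,3aS,4R,8aR)-3,4-dihydroxy-8a-methyl-3-isopropyl-octahydroazulene-6-carboxylate | COC(=O)C1=CC[C@@]2(C)CC[C@@](O)(C(C)C)[C@@H]2[C@H](O)C1 | intermediate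
15 | (3R,3aS,4R,8aR)-6-(hydroxymethyl)-8a-methyl-3-isopropyl-octahydroazulene-3,4-diol | OCC1=CC[C@@]2(C)CC[C@@](O)(C(C)C)[C@@H]2[C@H](O)C1 | intermediate
16 | 4-epi-jaeschkeanadiol (3R,3aS,4R,8aR) | CC1=CC[C@@]2(C)CC[C@@](O)(C(C)C)[C@@H]2[C@H](O)C1 | intermediate
17 | (3R,3aR,8aR)-3-hydroxy-6,8a-dimethyl-3-isopropyl-hexahydroazulen-4(1H)-one | CC1=CC[C@@]2(C)CC[C@@](O)(C(C)C)[C@@H]2C(=O)C1 | intermediate
18 | jaeschkeanadiol (3R,3aS,4S,8aR) | CC1=CC[C@@]2(C)CC[C@@](O)(C(C)C)[C@@H]2[C@@H](O)C1 | intermediate
19 | 4-acetoxybenzoyl chloride | CC(=O)Oc1ccc(cc1)C(Cl)=O | starting material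
20 | ferutinin O-acetate | CC1=CC[C@@]2(C)CC[C@@](O)(C(C)C)[C@@H]2[C@@H](OC(=O)c2ccc(OC(C)=O)cc2)C1 | intermediate
21 | ferutinin | CC1=CC[C@@]2(C)CC[C@@](O)(C(C)C)[C@@H]2[C@@H](OC(=O)c2ccc(O)cc2)C1 | target

## Summary

Total steps: 13. Longest linear sequence: 12 (steps 1, 3–13).

Steps most likely to fail:

- **Step 3 ([4+3]).** The cross-conjugated dienone is an untested diene, the Cope has an "inside" methyl, and ee may erode on heating. Fallback: abandon the cycloaddition and close the seven-membered ring by ring-closing metathesis on a cyclopentanone whose quaternary centre is set by Pd-catalysed asymmetric allylic alkylation, rejoining at an enone analogous to 7.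
- **Step 6 (semipinacol hydride shift).** A competing shift of the C4–H would give the regioisomeric 4-ketone, and the product could enolise and eliminate. Fallback: silylate 8 (TBS) and hydroborate the C3a=C4 alkene anti to the β-OTBS and the methyl. This sets H-3a α and the natural 4α-OH in one syn addition, and C3 is then oxidised for the i-Pr addition.
- **Step 7 (i-Pr addition to a hindered, enolisable ketone).** Enolisation or reduction may dominate. Fallback: add 2-propenylcerium instead, then hydrogenate the 1,1-disubstituted alkene selectively (Wilkinson's catalyst or diimide) in the presence of the trisubstituted ring alkene.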